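**Retrosynthetic overview**
1. The quinone is made last, from a 2,3,5,6-tetramethoxyphenyl group, by oxidative demethylation and hydrolysis of one vinylogous ester. The C4 methylene and the C8 methyl come from ketone-level handles by methylenation (at C8 followed by hydrogenation).
2. The C9–C11 bond and the C9/C10 stereocentres come from reductive benzylation of a bicyclic enone (C8=O, C9=C10) with a tetramethoxybenzyl bromide.
3. Rings A and B are formed together from a monocyclic cyclobutanone by a rhodium-catalysed cut-and-sew coupling. Ring B is the four-membered ring C5–C6–C7–C8 enlarged by C9 and C10, and ring A closes in the same event (C5–C10).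
4. Enabling feature: the strained acyl–quaternary bond C8(=O)–C5 of the cyclobutanone, held by the chain C4–C3–C2–C1 (the rest of ring A) within reach of the C9≡C10 triple bond.
5. The cyclobutanone (C5 configuration) comes from an (E)-alkenylcyclopropanol by Shi epoxidation and a semipinacol three-to-four ring expansion. Ring order: cyclopropane, cyclobutane, rings A and B together, quinone.

Key step: step 7

Remark: locants C1–C11 are those of the sesquiterpene part of the target (ring A = C1–C5 and C10, methylene on C4; ring B = C5–C10; C11 = benzylic CH2). α/β mean below/above the decalin drawn with the C5 methyl up. Hept-5-yn-1-ol is taken as a purchasable alkynol.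

**Route**

Step 1
Reactants: 1 hept-5-yn-1-ol
Product: 2 hept-5-ynal
Conditions: TEMPO (10 mol%), PhI(OAc)2, CH2Cl2, rt
Reagents that add atoms: none
Why: Oxoammonium (TEMPO) oxidation takes a primary alcohol to the aldehyde without over-oxidation and leaves the internal alkyne untouched.

Step 2
Reactants: 2 hept-5-ynal
Product: 3 ethyl (2E)-2-methylnon-2-en-7-ynoate
Conditions: Ph3P=C(CH3)CO2Et, CH2Cl2, rt
Reagents that add atoms: ethyl 2-(triphenylphosphoranylidene)propanoate, CCOC(=O)C(C)=P(c1ccccc1)(c1ccccc1)c1ccccc1
Why: Wittig olefination with a stabilised α-branched ylide should give the (E)-trisubstituted enoate, with the ester trans to the chain.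

Step 3
Reactants: 3 ethyl (2E)-2-methylnon-2-en-7-ynoate
Product: 4 1-[(2E)-non-2-en-7-yn-2-yl]cyclopropan-1-ol
Conditions: EtMgBr (3 equiv, slow addition), Ti(OiPr)4 (0.5 equiv), THF, 0 °C to rt; aq. NH4Cl
Reagents that add atoms: ethylmagnesium bromide, CC[Mg]Br
Why: Kulinkovich cyclopropanation, in which the titanacyclopropane formed from EtMgBr and Ti(OiPr)4 adds twice to the ester carbonyl; the α-methyl-β-alkyl enoate should resist conjugate addition and the alkene geometry is not touched.

Step 4
Reactants: 4 1-[(2E)-non-2-en-7-yn-2-yl]cyclopropan-1-ol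
Product: 5 tert-butyl(dimethyl){1-[(2E)-non-2-en-7-yn-2-yl]cyclopropoxy}silane
Conditions: TBSOTf, 2,6-lutidine, CH2Cl2, −78 to 0 °C
Reagents that add atoms: tert-butyldimethylsilyl trifluoromethanesulfonate, CC(C)(C)[Si](C)(C)OS(=O)(=O)C(F)(F)F
Why: Silylation of the tertiary cyclopropanol with a silyl triflate and a hindered base protects it against ring opening and supplies the silyl group that is relayed in step 6.

Step 5
Reactants: 5 tert-butyl(dimethyl){1-[(2E)-non-2-en-7-yn-2-yl]cyclopropoxy}silane
Product: 6 tert-butyl{1-[(2S,3R)-3-(hex-4-yn-1-yl)-2-methyloxiran-2-yl]cyclopropoxy}dimethylsilane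
Conditions: D-fructose-derived Shi ketone (1,2:4,5-di-O-isopropylidene-β-D-erythro-2,3-hexodiulo-2,6-pyranose, 30 mol%), KHSO5 (as 2KHSO5·KHSO4·K2SO4), K2CO3, Bu4NHSO4 (cat.), MeCN/CH2(OMe)2/aq. Na2B4O7 buffer, 0 °C
Reagents that add atoms: potassium peroxymonosulfate, [K+].[O-]S(=O)(=O)OO
Why: Shi epoxidation, in which the chiral dioxirane formed in situ should epoxidise the (E)-trisubstituted alkene through the spiro transition state on the face that gives the (2S,3R)-oxirane (same sense as for 1-phenylcyclohexene and geranyl-type alkenes), so both new stereocentres are catalyst-controlled.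

Step 6
Reactants: 6 tert-butyl{1-[(2S,3R)-3-(hex-4-yn-1-yl)-2-methyloxiran-2-yl]cyclopropoxy}dimethylsilane
Product: 7 (2R)-2-[(1R)-1-(tert-butyldimethylsilyloxy)hept-5-yn-1-yl]-2-methylcyclobutan-1-one
Conditions: TBSOTf (10 mol%), CH2Cl2, −78 °C; Et3N quench
Reagents that add atoms: none
Why: Semipinacol (Suzuki–Tsuchihashi type) rearrangement of a 2,3-epoxy silyl ether, in which a cyclopropane C–C bond migrates anti to the breaking tertiary C–O bond (inversion, giving the (R)-quaternary carbon that becomes C5) with relief of cyclopropane strain, and silyl transfer from the oxocarbenium ion to the new alkoxide leaves the retained (R)-carbinol as its silyl ether.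

Step 7
Reactants: 7 (2R)-2-[(1R)-1-(tert-butyldimethylsilyloxy)hept-5-yn-1-yl]-2-methylcyclobutan-1-one
Product: 8 (4aS,5R)-5-(tert-butyldimethylsilyloxy)-1,4a-dimethyl-4,4a,5,6,7,8-hexahydronaphthalen-2(3H)-one (bicyclic enone: C8 ketone, C9=C10, 5β-methyl, 4α-silyloxy)
Conditions: [Rh(C2H4)2Cl]2 (5 mol%), P[3,5-(CF3)2C6H3]3 (20 mol%), 1,4-dioxane, 130 °C, sealed tube
Reagents that add atoms: none
Why: Monovalent rhodium, guided by the tethered alkyne, should insert into the strained acyl–C5 bond of the cyclobutanone to give a rhodacyclopentanone; syn insertion of the C9≡C10 alkyne into the Rh–C5 bond and acyl–alkenyl reductive elimination then give the enone and return the catalyst. The closest known reaction type is the rhodium-catalysed intramolecular cut-and-sew carboacylation of alkynes by cyclobutanones that carry the alkyne on a chain at the α-carbon, which gives cyclohexenone-fused bicycles. Ring A closes by 6-exo-dig carbometalation (C5–C10 bond); ring B is not closed but enlarged, the four-membered C5–C6–C7–C8 ring taking up C9 and C10 in a formal [4+2] two-atom ring expansion (C8–C9 bond). No new stereocentre is formed: the quaternary C5 set in step 6 is carried over with retention, because C–C oxidative addition and migratory insertion both retain configuration at the sp3 carbon. The step needs cleavage of the proximal C8–C5 bond in preference to the distal C8–C7 bond, and coupling in preference to decarbonylation to a cyclopropane. The four-carbon chain, which allows only the fused mode of alkyne insertion from the proximal rhodacycle, and the electron-poor phosphine, which speeds reductive elimination, should secure both.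

Step 8
Reactants: 9 1,2,4,5-tetramethoxybenzene
Product: 11 (2,3,5,6-tetramethoxyphenyl)methanol, via aryllithium 10 (not isolated)
Conditions: n-BuLi, TMEDA, THF, 0 °C; (CH2O)n, 0 °C to rt; H2O
Reagents that add atoms: formaldehyde (from paraformaldehyde), C=O
Why: Directed ortho-lithiation at a ring position flanked by two methoxy groups, followed by trapping of the aryllithium with formaldehyde, gives the benzylic alcohol.

Step 9
Reactants: 11 (2,3,5,6-tetramethoxyphenyl)methanol
Product: 12 3-(bromomethyl)-1,2,4,5-tetramethoxybenzene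
Conditions: PBr3, Et2O, 0 °C
Reagents that add atoms: phosphorus tribromide, BrP(Br)Br
Why: Substitution of an electron-rich benzylic alcohol by bromide through its bromophosphite.

Step 10
Reactants: 8 bicyclic enone (4α-silyloxy, 5β-methyl), 12 3-(bromomethyl)-1,2,4,5-tetramethoxybenzene
Product: 14 trans-fused decalin-8-one with 4α-OTBS, 5β-methyl, 9β-methyl, 9α-(2,3,5,6-tetramethoxybenzyl) and 10α-H, via lithium enolate 13 (not isolated)
Conditions: Li (2.2 equiv), t-BuOH (1.0 equiv), NH3(l)/THF, −78 °C; then 12, THF, −78 to −33 °C; NH4Cl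
Reagents that add atoms: none
Why: Birch-type reductive alkylation, in which axial protonation of C10 on the α-face gives the trans-fused enolate regiospecifically and the benzyl bromide then attacks C9 anti to the axial C5 methyl (α-face), setting the 9β-methyl/9α-benzyl quaternary centre; the axial 4α-oxygen matches the axial oxygen of the dioxolane ketals commonly used on such enones.

Step 11
Reactants: 14 trans-fused decalin-8-one
Product: 15 8-methylene decalin (4α-OTBS, 5β-methyl, 9β-methyl, 9α-tetramethoxybenzyl, 10α-H)
Conditions: Ph3PCH3Br, KOt-Bu, toluene, 100 °C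
Reagents that add atoms: methyltriphenylphosphonium bromide, C[P+](c1ccccc1)(c1ccccc1)c1ccccc1.[Br-]
Why: Wittig methylenation with excess non-stabilised ylide at elevated temperature, as is usual for a ketone next to a quaternary carbon; no epimerisable centre is present.

Step 12
Reactants: 15 8-methylene decalin
Product: 16 8β-methyl decalin (4α-OTBS, 5β-methyl, 9β-methyl, 9α-tetramethoxybenzyl, 10α-H)
Conditions: H2 (1 atm), PtO2, EtOAc, rt
Reagents that add atoms: none
Why: Heterogeneous hydrogenation from the α-face, which is opposite to the two axial β-methyl groups at C9 and C5, should add the C8 hydrogen axially and leave the new methyl equatorial (8β).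

Step 13
Reactants: 16 8β-methyl decalin silyl ether
Product: 17 4α-hydroxy decalin (5β,8β,9β-trimethyl, 9α-tetramethoxybenzyl, 10α-H)
Conditions: Bu4NF, THF, 50 °C
Reagents that add atoms: none
Why: Fluoride-mediated cleavage of the secondary silyl ether.

Step 14
Reactants: 17 4α-hydroxy decalin
Product: 18 decalin-4-one (5β,8β,9β-trimethyl, 9α-tetramethoxybenzyl, 10α-H)
Conditions: Dess–Martin periodinane, CH2Cl2, rt
Reagents that add atoms: none
Why: Dess–Martin oxidation of the hindered secondary alcohol under neutral conditions; the C4 stereocentre, used only as a relay, is erased here.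

Step 15
Reactants: 18 decalin-4-one
Product: 19 4-methylene decalin carrying the 9α-(2,3,5,6-tetramethoxybenzyl) group (5β,8β,9β-trimethyl, 10α-H)
Conditions: Ph3PCH3Br, KOt-Bu, toluene, 100 °C
Reagents that add atoms: methyltriphenylphosphonium bromide, C[P+](c1ccccc1)(c1ccccc1)c1ccccc1.[Br-]
Why: Wittig methylenation of the neopentyl-type ketone installs the exocyclic methylene only after the C8 alkene has been reduced, so no selectivity between two alkenes is needed.

Step 16
Reactants: 19 4-methylene decalin tetramethoxyarene
Product: 20 3-(decalinylmethyl)-2,5-dimethoxy-1,4-benzoquinone (O-methyl ether of the target)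
Conditions: (NH4)2Ce(NO3)6, MeCN/H2O, 0 °C
Reagents that add atoms: water, O
Why: Oxidative demethylation of a para-dimethoxyarene by tetravalent cerium (arene radical cation, addition of water, loss of methanol); both para pairs lead to the same 2,5-dimethoxyquinone and the 1,1-disubstituted alkene should not be oxidised.

Step 17
Reactants: 20 2,5-dimethoxyquinone
Product: 21 ilimaquinone (5S,8S,9R,10S)
Conditions: HClO4 (aq., about 1 M overall), THF, 0 °C to rt, stopped at full conversion
Reagents that add atoms: water, O
Why: Acid-catalysed hydrolysis of a vinylogous ester, in which the methoxy group flanked by the bulky side chain is twisted out of conjugation and should be the one replaced by water, as in the usual preparation of 3-alkyl-2-hydroxy-5-methoxy-1,4-benzoquinones from their dimethyl ethers.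

**Compound list**
1 | hept-5-yn-1-ol | CC#CCCCCO | starting material
2 | hept-5-ynal | CC#CCCCC=O | intermediate
3 | ethyl (2E)-2-methylnon-2-en-7-ynoate | CC#CCCC/C=C(\C)C(=O)OCC | intermediate
4 | 1-[(2E)-non-2-en-7-yn-2-yl]cyclopropan-1-ol | CC#CCCC/C=C(\C)C1(O)CC1 | intermediate
5 | tert-butyl(dimethyl){1-[(2E)-non-2-en-7-yn-2-yl]cyclopropoxy}silane | CC#CCCC/C=C(\C)C1(O[Si](C)(C)C(C)(C)C)CC1 | intermediate
6 | tert-butyl{1-[(2S,3R)-3-(hex-4-yn-1-yl)-2-methyloxiran-2-yl]cyclopropoxy}dimethylsilane | CC#CCCC[C@H]1O[C@]1(C)C2(O[Si](C)(C)C(C)(C)C)CC2 | intermediate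
7 | (2R)-2-[(1R)-1-(tert-butyldimethylsilyloxy)hept-5-yn-1-yl]-2-methylcyclobutan-1-one | CC#CCCC[C@@H](O[Si](C)(C)C(C)(C)C)[C@@]1(C)CCC1=O | intermediate
8 | (4aS,5R)-5-(tert-butyldimethylsilyloxy)-1,4a-dimethyl-4,4a,5,6,7,8-hexahydronaphthalen-2(3H)-one | CC1=C2CCC[C@@H](O[Si](C)(C)C(C)(C)C)[C@@]2(C)CCC1=O | intermediate
9 | 1,2,4,5-tetramethoxybenzene | COc1cc(OC)c(OC)cc1OC | starting material
10 | (2,3,5,6-tetramethoxyphenyl)lithium | [Li]c1c(OC)c(OC)cc(OC)c1OC | intermediate
11 | (2,3,5,6-tetramethoxyphenyl)methanol | OCc1c(OC)c(OC)cc(OC)c1OC | intermediate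
12 | 3-(bromomethyl)-1,2,4,5-tetramethoxybenzene | BrCc1c(OC)c(OC)cc(OC)c1OC | intermediate
13 | lithium C8-enolate of the trans-fused decalin (4α-OTBS, 5β-methyl, 9-methyl, 10α-H) | CC(C)(C)[Si](C)(C)O[C@@H]1CCC[C@H]2C(C)=C([O-])CC[C@]12C.[Li+] | intermediate
14 | trans-fused decalin-8-one, 4α-OTBS, 5β-methyl, 9β-methyl, 9α-(2,3,5,6-tetramethoxybenzyl), 10α-H | CC(C)(C)[Si](C)(C)O[C@@H]1CCC[C@H]2[C@](C)(Cc3c(OC)c(OC)cc(OC)c3OC)C(=O)CC[C@]12C | intermediate
15 | 8-methylene analogue of 14 | CC(C)(C)[Si](C)(C)O[C@@H]1CCC[C@H]2[C@](C)(Cc3c(OC)c(OC)cc(OC)c3OC)C(=C)CC[C@]12C | intermediate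
16 | 8β-methyl decalin, 4α-OTBS, 5β,9β-dimethyl, 9α-(2,3,5,6-tetramethoxybenzyl), 10α-H | CC(C)(C)[Si](C)(C)O[C@@H]1CCC[C@H]2[C@](C)(Cc3c(OC)c(OC)cc(OC)c3OC)[C@@H](C)CC[C@]12C | intermediate
17 | 4α-hydroxy decalin, 5β,8β,9β-trimethyl, 9α-(2,3,5,6-tetramethoxybenzyl), 10α-H | O[C@@H]1CCC[C@H]2[C@](C)(Cc3c(OC)c(OC)cc(OC)c3OC)[C@@H](C)CC[C@]12C | intermediate
18 | decalin-4-one, 5β,8β,9β-trimethyl, 9α-(2,3,5,6-tetramethoxybenzyl), 10α-H | O=C1CCC[C@H]2[C@](C)(Cc3c(OC)c(OC)cc(OC)c3OC)[C@@H](C)CC[C@]12C | intermediate
19 | 4-methylene decalin, 5β,8β,9β-trimethyl, 9α-(2,3,5,6-tetramethoxybenzyl), 10α-H | C=C1CCC[C@H]2[C@](C)(Cc3c(OC)c(OC)cc(OC)c3OC)[C@@H](C)CC[C@]12C | intermediate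
20 | 2,5-dimethoxy-3-{[(5S,8S,9R,10S)-decalinyl]methyl}-1,4-benzoquinone (O-methyl ilimaquinone) | C=C1CCC[C@H]2[C@](C)(CC3=C(OC)C(=O)C=C(OC)C3=O)[C@@H](C)CC[C@]12C | intermediate
21 | ilimaquinone | C=C1CCC[C@H]2[C@](C)(CC3=C(O)C(=O)C=C(OC)C3=O)[C@@H](C)CC[C@]12C | target

**Step count and risks**

Total step count: 17. Longest linear sequence: 15 (steps 1–7 and 10–17).

Steps most likely to fail:

1. Step 7. Insertion of rhodium into the hindered acyl–quaternary C–C bond may be slow, so that loss of CO from the rhodacycle (decarbonylation to a cyclopropane) or alkyne oligomerisation takes over. The fallback uses a temporary directing group in place of free-ketone activation. It sets out from 7: condensation with 2-amino-3-methylpyridine (TsOH cat., toluene, removal of water) should give the N-(3-methylpyridin-2-yl) ketimine of the cyclobutanone F1. Chelation-assisted C–C activation with [Rh(C2H4)2Cl]2 and a triarylphosphine in dioxane, where the imidoyl rhodacycle cannot extrude CO, followed by the same alkyne insertion, should give the N-(3-methylpyridin-2-yl) ketimine of the bicyclic enone F2. Hydrolysis with aqueous oxalic acid in THF comes back to the route at 8.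

2. Step 17. Water may attack the wrong methoxy-bearing carbon, hydrolysis may run on to the dihydroxyquinone, or the acid may move the exocyclic double bond into ring A. The fallback replaces selective hydrolysis by full hydrolysis in base and selective O-methylation. It sets out from 20: aqueous NaOH in THF should hydrolyse both vinylogous esters to the 2,5-dihydroxy-3-(decalinylmethyl)-1,4-benzoquinone F3 under conditions that leave the alkene alone. Me3SiCHN2 (1 equiv) in MeOH/toluene at 0 °C should then methylate the less hindered hydroxyl, the one remote from the side chain, which comes back to the route at 21.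

3. Step 3. The titanacyclopropane may exchange with the internal alkyne, or add in conjugate fashion to the enoate instead of to the carbonyl. The fallback cyclopropanates a silyl dienol ether instead of an ester. It sets out from 2: Wittig reaction with 3-(triphenylphosphoranylidene)butan-2-one (toluene, reflux) should give (3E)-3-methyldec-3-en-8-yn-2-one F4. TBSOTf and Et3N should give the cross-conjugated tert-butyldimethylsilyl dienol ether F5. Simmons–Smith cyclopropanation (Et2Zn, CH2I2, CH2Cl2, 0 °C) of the electron-rich enol ether double bond comes back to the route at 5, bypassing 3 and 4.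

Further compounds
F1 | step 7 | N-(3-methylpyridin-2-yl) ketimine of cyclobutanone 7 | CC#CCCC[C@@H](O[Si](C)(C)C(C)(C)C)[C@@]1(C)CCC1=Nc1ncccc1C
F2 | step 7 | N-(3-methylpyridin-2-yl) ketimine of enone 8 | CC1=C2CCC[C@@H](O[Si](C)(C)C(C)(C)C)[C@@]2(C)CCC1=Nc1ncccc1C
F3 | step 17 | 2,5-dihydroxy-3-{[(5S,8S,9R,10S)-decalinyl]methyl}-1,4-benzoquinone | C=C1CCC[C@H]2[C@](C)(CC3=C(O)C(=O)C=C(O)C3=O)[C@@H](C)CC[C@]12C
F4 | step 3 | (3E)-3-methyldec-3-en-8-yn-2-one | CC#CCCC/C=C(\C)C(C)=O
F5 | step 3 | tert-butyl(dimethyl){[(3E)-3-methyldeca-1,3-dien-8-yn-2-yl]oxy}silane | CC#CCCC/C=C(\C)C(=C)O[Si](C)(C)C(C)(C)C
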